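The route rests on disconnecting C7–C8 of the seven-membered carbocycle (C1, C5, C6, C7, C8, C9, C10). C7 is the β-carbon of the C12 lactone carbonyl and is flanked only by the C8 and C9 methylenes, so a primary C8 radical can close the ring 7-exo onto a planar butenolide anchored at C6. That single operation forms the carbocycle, the cis ring fusion at C7 and the C11 methyl stereocentre. Its precursor is an open-chain C8 iodide carrying the C6 3-methylbutenolide, a trans C1/C5 acetonide, a C4 silyl ether and C2 masked as a carbinol, assembled from a D-threitol acetonide, a (Z)-crotylboronate and (R)-but-3-yn-2-ol.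

Key step: step 16

Remarks on the chemistry
- Numbering: ring C1 (tertiary carbinol), C5 (angelate carbon), C6 (lactone O–CH), C7–C10; chain C2 (ketone), C3, C4 (carbinol); lactone C11, C12. Target descriptors in this numbering: 1S,4R,5S,6R,7S,10S,11R; the C1/C5 oxygens are trans on the carbocycle.
- C2 is a secondary alcohol only for the cyclization (steps 15–17). A C2 ketone would lie 1,5 to the C8 radical, inviting 5-exo attack on the carbonyl and acyl transfer from C1 to C8 (Dowd–Beckwith-type). The temporary C2 configuration is of no consequence.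
- Relative to the C5 alkoxy centre, the target needs the C2 carbon to enter C1 in the Felkin–Anh sense, so C2 is brought in last as a non-chelating acetylide onto a ketone that already carries C10.
- The C4 silyl ether is TBDPS (tert-butyldiphenylsilyl) so that it survives both acetonide cleavages.
- Assumption: compound 1 is taken as commercial; otherwise it is two steps (acetonide formation, LiAlH4) from diethyl (2S,3S)-tartrate.

Step 1
Reactants: 1 (4R,5R)-2,2-dimethyl-1,3-dioxolane-4,5-dimethanol
Product: 2 [(4R,5R)-5-(benzyloxymethyl)-2,2-dimethyl-1,3-dioxolan-4-yl]methanol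
Conditions: NaH (1.0 equiv), BnBr (1.0 equiv), Bu4NI (cat.), THF, 0 °C to rt
Reagents that add atoms: benzyl bromide, BrCc1ccccc1
Why: Williamson etherification of the monoalkoxide of the C2-symmetric diol should give mainly the mono-benzyl ether, and no stereocentre is touched.

Step 2
Reactants: 2 [(4R,5R)-5-(benzyloxymethyl)-2,2-dimethyl-1,3-dioxolan-4-yl]methanol
Product: 3 (4S,5R)-5-(benzyloxymethyl)-2,2-dimethyl-1,3-dioxolane-4-carbaldehyde
Conditions: Dess–Martin periodinane, NaHCO3, CH2Cl2, 0 °C to rt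
Reagents that add atoms: none
Why: Dess–Martin oxidation of the primary alcohol under buffered conditions should give the α-alkoxy aldehyde (the future C1), whose trans-dioxolane stereocentre is not prone to epimerization.

Step 3
Reactants: 3 (4S,5R)-5-(benzyloxymethyl)-2,2-dimethyl-1,3-dioxolane-4-carbaldehyde; 4 (Z)-crotylboronic acid pinacol ester
Product: 6 (1R,2S)-1-[(4R,5R)-5-(benzyloxymethyl)-2,2-dimethyl-1,3-dioxolan-4-yl]-2-methylbut-3-en-1-ol, via pinacol borate ester 5 (not isolated)
Conditions: toluene (concentrated), 4 Å sieves, rt, 48 h; then aq. NaHCO3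
Reagents that add atoms: none
Why: Allylboration through a closed chair (Zimmerman–Traxler) transition state: the (Z)-crotyl geometry should place C10–CH3 syn to C1–OH, and Felkin/Cornforth attack anti to the C5–O bond should fix C10 as S (the C1 carbinol is oxidized in step 6).

Step 4
Reactants: 6 (1R,2S)-1-[(4R,5R)-5-(benzyloxymethyl)-2,2-dimethyl-1,3-dioxolan-4-yl]-2-methylbut-3-en-1-ol
Product: 8 (1R,2S)-1-[(4R,5R)-5-(benzyloxymethyl)-2,2-dimethyl-1,3-dioxolan-4-yl]-2-methylbutane-1,4-diol, via alkylborane 7 (not isolated)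
Conditions: 9-BBN (2.5 equiv), THF, 0 °C to rt; then NaOH, H2O2, 0 °C
Reagents that add atoms: hydrogen peroxide, OO
Why: Anti-Markovnikov hydroboration–oxidation of the terminal alkene should give the primary C8 alcohol without touching the benzyl ether or the acetonide.

Step 5
Reactants: 8 (1R,2S)-1-[(4R,5R)-5-(benzyloxymethyl)-2,2-dimethyl-1,3-dioxolan-4-yl]-2-methylbutane-1,4-diol
Product: 9 (1R,2S)-1-[(4R,5R)-5-(benzyloxymethyl)-2,2-dimethyl-1,3-dioxolan-4-yl]-4-[(tert-butyldimethylsilyl)oxy]-2-methylbutan-1-ol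
Conditions: TBSCl (1.05 equiv), imidazole, CH2Cl2, −20 to 0 °C
Reagents that add atoms: tert-butyldimethylsilyl chloride, CC(C)(C)[Si](C)(C)Cl
Why: Silylation should be selective for the primary C8 hydroxyl over the hindered secondary C1 hydroxyl.

Step 6
Reactants: 9 (1R,2S)-1-[(4R,5R)-5-(benzyloxymethyl)-2,2-dimethyl-1,3-dioxolan-4-yl]-4-[(tert-butyldimethylsilyl)oxy]-2-methylbutan-1-ol
Product: 10 (2S)-1-[(4S,5R)-5-(benzyloxymethyl)-2,2-dimethyl-1,3-dioxolan-4-yl]-4-[(tert-butyldimethylsilyl)oxy]-2-methylbutan-1-one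
Conditions: Dess–Martin periodinane, NaHCO3, CH2Cl2, 0 °C to rt
Reagents that add atoms: none
Why: Dess–Martin oxidation under buffered, non-basic conditions should give the C1 ketone without epimerizing the adjacent C10 stereocentre.

Step 7
Reactants: 11 (R)-but-3-yn-2-ol
Product: 12 (R)-(but-3-yn-2-yloxy)(tert-butyl)diphenylsilane
Conditions: TBDPSCl, imidazole, DMF, rt
Reagents that add atoms: tert-butyldiphenylsilyl chloride, CC(C)(C)[Si](Cl)(c1ccccc1)c1ccccc1
Why: Standard silylation of the secondary propargylic alcohol, which leaves the C4 stereocentre untouched.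

Step 8
Reactants: 10 (2S)-1-[(4S,5R)-5-(benzyloxymethyl)-2,2-dimethyl-1,3-dioxolan-4-yl]-4-[(tert-butyldimethylsilyl)oxy]-2-methylbutan-1-one; 12 (R)-(but-3-yn-2-yloxy)(tert-butyl)diphenylsilane
Product: 15 tert-butyl carbonate of the C1 alkynyl carbinol (1R,4R,5S,6R,10S), via lithium acetylide 13 (not isolated), via lithium alkoxide 14 (not isolated)
Conditions: 12, n-BuLi, THF, −78 °C; then 10, −78 °C; then Boc2O, −78 to 0 °C
Reagents that add atoms: di-tert-butyl dicarbonate, CC(C)(C)OC(=O)OC(=O)OC(C)(C)C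
Why: 1,2-Addition of the non-chelating lithium acetylide under Felkin–Anh control (attack anti to the C5–O bond, reinforced by the C10 centre) should set C1 in the spatial arrangement of the target, and the tertiary alkoxide is trapped in the same flask as its tert-butyl carbonate.

Step 9
Reactants: 15 tert-butyl carbonate of the C1 alkynyl carbinol (1R,4R,5S,6R,10S)
Product: 17 α-hydroxy ketone with C1 hydroxyl and C2 ketone (1S,4R,5S,6R,10S), via cyclic enol carbonate 16 (not isolated)
Conditions: Ph3PAuNTf2 (3 mol%), CH2Cl2, rt; then K2CO3 (cat.), MeOH, 0 °C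
Reagents that add atoms: none
Why: Activation of the alkyne by monovalent gold should induce 5-exo-dig attack of the carbonate carbonyl oxygen on C2 with loss of isobutene (the known cyclization of propargylic tert-butyl carbonates to 4-alkylidene-1,3-dioxolan-2-ones), which places oxygen regiospecifically at C2, and methanolysis of the enol carbonate should release the α-hydroxy ketone.

Step 10
Reactants: 17 α-hydroxy ketone with C1 hydroxyl and C2 ketone (1S,4R,5S,6R,10S)
Product: 18 C7 primary alcohol (1S,4R,5S,6R,10S)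
Conditions: H2 (1 atm), Pd/C, EtOAc, rt
Reagents that add atoms: none
Why: Hydrogenolysis of the benzyl ether should be clean because no C=C or C≡C bond remains, and the silyl ethers, ketone and acetonide are inert in ethyl acetate.

Step 11
Reactants: 18 C7 primary alcohol (1S,4R,5S,6R,10S)
Product: 19 C7 aldehyde (1S,4R,5S,6S,10S)
Conditions: Dess–Martin periodinane, NaHCO3, CH2Cl2, 0 °C
Reagents that add atoms: none
Why: Dess–Martin oxidation of the only primary alcohol should give the aldehyde while the tertiary C1 hydroxyl is inert (the C6 descriptor changes by priority only).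

Step 12
Reactants: 19 C7 aldehyde (1S,4R,5S,6S,10S); 20 ethyl 2-[bis(2,2,2-trifluoroethoxy)phosphoryl]propanoate
Product: 22 ethyl (Z)-enoate C7=C11(CH3)–C12 (1S,4R,5S,6R,10S), via potassium phosphonate 21 (not isolated)
Conditions: 20, KN(SiMe3)2, 18-crown-6, THF, −78 °C; then 19
Reagents that add atoms: none
Why: The Still–Gennari variant of the Horner–Wadsworth–Emmons reaction should give the (Z)-trisubstituted enoate, which places the ester cis to C6 as lactonization requires.

Step 13
Reactants: 22 ethyl (Z)-enoate C7=C11(CH3)–C12 (1S,4R,5S,6R,10S)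
Product: 24 butenolide with C1/C5 acetonide and free C8 hydroxyl (1S,4R,5S,6R,10S), via triol butenolide 23 (not isolated)
Conditions: CF3CO2H/H2O/THF, 0 °C to rt; evaporate; then 2,2-dimethoxypropane, PPTS, acetone, rt; aq. NH4Cl
Reagents that add atoms: 2,2-dimethoxypropane, COC(C)(C)OC
Why: Aqueous acid should cleave the C5/C6 acetonide and the primary silyl ether, the (Z)-γ-hydroxy enoate then lactonizes at O6 (five-membered ring) to the butenolide, and acetonide formation can afterwards engage only the vicinal C1/C5 diol.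

Step 14
Reactants: 24 butenolide with C1/C5 acetonide and free C8 hydroxyl (1S,4R,5S,6R,10S)
Product: 25 C8 iodide with C2 ketone (1S,4R,5S,6R,10S)
Conditions: I2, PPh3, imidazole, CH2Cl2, 0 °C
Reagents that add atoms: iodine, II
Why: Appel-type iodination of the only free (primary) hydroxyl proceeds under neutral conditions that the butenolide tolerates.

Step 15
Reactants: 25 C8 iodide with C2 ketone (1S,4R,5S,6R,10S)
Product: 26 iodo butenolide with C2 carbinol (1R,2R,4R,5S,6R,10S)
Conditions: (S)-2-methyl-CBS-oxazaborolidine (20 mol%), BH3·SMe2, THF, −20 °C; MeOH quench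
Reagents that add atoms: none
Why: Corey–Bakshi–Shibata reduction of the hindered ketone, with the quaternary C1 as the large group, should give the (2R)-carbinol under reagent control (the centre is removed again in step 17) while lactone and iodide are untouched.

Step 16
Reactants: 26 iodo butenolide with C2 carbinol (1R,2R,4R,5S,6R,10S)
Product: 27 cis-fused bicyclic lactone with C1/C5 acetonide and C2 carbinol (1R,2R,4R,5S,6R,7S,10S,11R)
Conditions: Bu3SnH (1.5 equiv), AIBN (0.3 equiv), syringe pump over 10 h into 26 in benzene (2 mM), 80 °C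
Reagents that add atoms: none
Why: The tributyltin radical abstracts iodine from C8 and the nucleophilic primary radical adds to C7, the electron-poor β-carbon of the butenolide, in a 7-exo-trig closure; the C11 α-carbonyl radical then takes hydrogen from Bu3SnH, which carries the chain. The closest known reaction type is the tin hydride-mediated radical conjugate cyclization onto unsaturated lactones, for which seven-membered exo closures are documented. C7 is set by the tether, which leaves C6 on one face of the planar butenolide, so C8 can reach only that face and the ring fusion must be cis. C11 is set in the hydrogen transfer, which should occur on the convex face of the new cis-fused bicycle, anti to the fresh C7–C8 bond, leaving the methyl on the concave face as in the target. The step needs cyclization to outrun direct reduction and hydrogen translocation: slow addition keeps the stannane dilute, the trans C1/C5 acetonide holds C6 and C10 gauche, and with C2 as a carbinol no carbonyl lies 1,5 to the radical.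

Step 17
Reactants: 27 cis-fused bicyclic lactone with C1/C5 acetonide and C2 carbinol (1R,2R,4R,5S,6R,7S,10S,11R)
Product: 28 protected core with C2 ketone (1S,4R,5S,6R,7S,10S,11R)
Conditions: Dess–Martin periodinane, NaHCO3, CH2Cl2, 0 °C to rt
Reagents that add atoms: none
Why: Dess–Martin oxidation of the C2 carbinol under buffered neutral conditions should restore the ketone without epimerizing C11.

Step 18
Reactants: 28 protected core with C2 ketone (1S,4R,5S,6R,7S,10S,11R)
Product: 29 C1/C5 diol (1S,4R,5S,6R,7S,10S,11R)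
Conditions: AcOH/H2O (4:1), 40 °C
Reagents that add atoms: none
Why: Mild aqueous acid should hydrolyse the strained trans-fused acetonide while the secondary TBDPS ether and the lactone stay intact.

Step 19
Reactants: 29 C1/C5 diol (1S,4R,5S,6R,7S,10S,11R); 30 angelic acid
Product: 32 C5 angelate C4 TBDPS ether (1S,4R,5S,6R,7S,10S,11R), via mixed anhydride 31 (not isolated)
Conditions: 30, 2,4,6-trichlorobenzoyl chloride, Et3N, toluene, rt; then 29, toluene, 75 °C (no DMAP)
Reagents that add atoms: none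
Why: Yamaguchi-type esterification through the preformed mixed anhydride acylates the secondary C5 hydroxyl (the tertiary C1 hydroxyl is inert) and is known to limit Z-to-E isomerization of the angeloyl group.

Step 20
Reactants: 32 C5 angelate C4 TBDPS ether (1S,4R,5S,6R,7S,10S,11R)
Product: 33 CNP0321985.1 (1S,4R,5S,6R,7S,10S,11R)
Conditions: HF·pyridine, pyridine, THF, 0 °C to rt
Reagents that add atoms: none
Why: Desilylation with buffered HF·pyridine should free the C4 hydroxyl without acyl migration, retro-aldol cleavage or epimerization at C11.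

Compound list
1 | (4R,5R)-2,2-dimethyl-1,3-dioxolane-4,5-dimethanol [(−)-2,3-O-isopropylidene-D-threitol] | OC[C@H]1OC(C)(C)O[C@@H]1CO | starting material
2 | [(4R,5R)-5-(benzyloxymethyl)-2,2-dimethyl-1,3-dioxolan-4-yl]methanol | OC[C@H]1OC(C)(C)O[C@@H]1COCc1ccccc1 | intermediate
3 | (4S,5R)-5-(benzyloxymethyl)-2,2-dimethyl-1,3-dioxolane-4-carbaldehyde | O=C[C@H]1OC(C)(C)O[C@@H]1COCc1ccccc1 | intermediate
4 | (Z)-crotylboronic acid pinacol ester | C/C=C\CB1OC(C)(C)C(C)(C)O1 | starting material
5 | pinacol borate ester of 6 (boron on the C1 oxygen) | C=C[C@H](C)[C@@H](OB2OC(C)(C)C(C)(C)O2)[C@H]1OC(C)(C)O[C@@H]1COCc1ccccc1 | intermediate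
6 | (1R,2S)-1-[(4R,5R)-5-(benzyloxymethyl)-2,2-dimethyl-1,3-dioxolan-4-yl]-2-methylbut-3-en-1-ol | C=C[C@H](C)[C@@H](O)[C@H]1OC(C)(C)O[C@@H]1COCc1ccccc1 | intermediate
7 | C8 alkylborane of 6 (9-BBN on C8; C1 oxygen as 9-BBN borinate) | B1(C2CCCC1CCC2)CC[C@H](C)[C@@H](OB3C4CCCC3CCC4)[C@H]5OC(C)(C)O[C@@H]5COCc6ccccc6 | intermediate
8 | (1R,2S)-1-[(4R,5R)-5-(benzyloxymethyl)-2,2-dimethyl-1,3-dioxolan-4-yl]-2-methylbutane-1,4-diol | OCC[C@H](C)[C@@H](O)[C@H]1OC(C)(C)O[C@@H]1COCc1ccccc1 | intermediate
9 | (1R,2S)-1-[(4R,5R)-5-(benzyloxymethyl)-2,2-dimethyl-1,3-dioxolan-4-yl]-4-[(tert-butyldimethylsilyl)oxy]-2-methylbutan-1-ol | CC(C)(C)[Si](C)(C)OCC[C@H](C)[C@@H](O)[C@H]1OC(C)(C)O[C@@H]1COCc1ccccc1 | intermediate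
10 | (2S)-1-[(4S,5R)-5-(benzyloxymethyl)-2,2-dimethyl-1,3-dioxolan-4-yl]-4-[(tert-butyldimethylsilyl)oxy]-2-methylbutan-1-one | CC(C)(C)[Si](C)(C)OCC[C@H](C)C(=O)[C@H]1OC(C)(C)O[C@@H]1COCc1ccccc1 | intermediate
11 | (R)-but-3-yn-2-ol | C[C@@H](O)C#C | starting material
12 | (R)-(but-3-yn-2-yloxy)(tert-butyl)diphenylsilane | C[C@@H](O[Si](c1ccccc1)(c1ccccc1)C(C)(C)C)C#C | intermediate
13 | lithium acetylide of 12 | C[C@@H](O[Si](c1ccccc1)(c1ccccc1)C(C)(C)C)C#C[Li] | intermediate
14 | lithium C1 alkoxide from addition of 13 to 10 | CC(C)(C)[Si](C)(C)OCC[C@H](C)[C@@](O[Li])(C#C[C@@H](C)O[Si](c2ccccc2)(c2ccccc2)C(C)(C)C)[C@H]1OC(C)(C)O[C@@H]1COCc1ccccc1 | intermediate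
15 | tert-butyl carbonate of the C1 alkynyl carbinol (C2≡C3 alkyne; C4 OTBDPS; C5/C6 acetonide; C7 OBn; C8 OTBS; 1R,4R,5S,6R,10S) | CC(C)(C)[Si](C)(C)OCC[C@H](C)[C@@](OC(=O)OC(C)(C)C)(C#C[C@@H](C)O[Si](c2ccccc2)(c2ccccc2)C(C)(C)C)[C@H]1OC(C)(C)O[C@@H]1COCc1ccccc1 | intermediate
16 | cyclic enol carbonate: (Z)-4-alkylidene-1,3-dioxolan-2-one spanning O1, C1 and C2 (1S,4R,5S,6R,10S) | CC(C)(C)[Si](C)(C)OCC[C@H](C)[C@]2(OC(=O)O/C2=C\[C@@H](C)O[Si](c3ccccc3)(c3ccccc3)C(C)(C)C)[C@H]1OC(C)(C)O[C@@H]1COCc1ccccc1 | intermediate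
17 | α-hydroxy ketone: C1 OH; C2 ketone; C4 OTBDPS; C5/C6 acetonide; C7 OBn; C8 OTBS (1S,4R,5S,6R,10S) | CC(C)(C)[Si](C)(C)OCC[C@H](C)[C@@](O)(C(=O)C[C@@H](C)O[Si](c2ccccc2)(c2ccccc2)C(C)(C)C)[C@H]1OC(C)(C)O[C@@H]1COCc1ccccc1 | intermediate
18 | C7 primary alcohol: 17 without the benzyl group (1S,4R,5S,6R,10S) | CC(C)(C)[Si](C)(C)OCC[C@H](C)[C@@](O)(C(=O)C[C@@H](C)O[Si](c2ccccc2)(c2ccccc2)C(C)(C)C)[C@H]1OC(C)(C)O[C@@H]1CO | intermediate
19 | C7 aldehyde (1S,4R,5S,6S,10S) | CC(C)(C)[Si](C)(C)OCC[C@H](C)[C@@](O)(C(=O)C[C@@H](C)O[Si](c2ccccc2)(c2ccccc2)C(C)(C)C)[C@H]1OC(C)(C)O[C@@H]1C=O | intermediate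
20 | ethyl 2-[bis(2,2,2-trifluoroethoxy)phosphoryl]propanoate | CCOC(=O)C(C)P(=O)(OCC(F)(F)F)OCC(F)(F)F | starting material
21 | potassium salt of the carbanion of 20 | [K+].CCOC(=O)[C-](C)P(=O)(OCC(F)(F)F)OCC(F)(F)F | intermediate
22 | ethyl (Z)-enoate: C7=C11(CH3)–C12O2Et on the C5/C6 acetonide (1S,4R,5S,6R,10S) | CC(C)(C)[Si](C)(C)OCC[C@H](C)[C@@](O)(C(=O)C[C@@H](C)O[Si](c2ccccc2)(c2ccccc2)C(C)(C)C)[C@H]1OC(C)(C)O[C@@H]1/C=C(/C)C(=O)OCC | intermediate
23 | triol butenolide: C6 3-methylbutenolide; free C1, C5 and C8 hydroxyls; C2 ketone; C4 OTBDPS (1S,4R,5S,6R,10S) | OCC[C@H](C)[C@@](O)(C(=O)C[C@@H](C)O[Si](c2ccccc2)(c2ccccc2)C(C)(C)C)[C@@H](O)[C@@H]1OC(=O)C(C)=C1 | intermediate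
24 | butenolide with C1/C5 acetonide and free C8 hydroxyl; C2 ketone; C4 OTBDPS (1S,4R,5S,6R,10S) | OCC[C@H](C)[C@]1(C(=O)C[C@@H](C)O[Si](c2ccccc2)(c2ccccc2)C(C)(C)C)OC(C)(C)O[C@H]1[C@@H]2OC(=O)C(C)=C2 | intermediate
25 | C8 iodide with C2 ketone (1S,4R,5S,6R,10S) | ICC[C@H](C)[C@]1(C(=O)C[C@@H](C)O[Si](c2ccccc2)(c2ccccc2)C(C)(C)C)OC(C)(C)O[C@H]1[C@@H]2OC(=O)C(C)=C2 | intermediate
26 | cyclization precursor: iodo butenolide with C1/C5 acetonide, C2 carbinol and C4 OTBDPS (1R,2R,4R,5S,6R,10S) | ICC[C@H](C)[C@]1([C@H](O)C[C@@H](C)O[Si](c2ccccc2)(c2ccccc2)C(C)(C)C)OC(C)(C)O[C@H]1[C@@H]2OC(=O)C(C)=C2 | intermediate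
27 | cyclization product: cis-fused bicyclic lactone with C1/C5 acetonide, C2 carbinol and C4 OTBDPS (1R,2R,4R,5S,6R,7S,10S,11R) | CC1(C)O[C@H]2[C@@H]3OC(=O)[C@H](C)[C@@H]3CC[C@H](C)[C@@]2(O1)[C@H](O)C[C@@H](C)O[Si](c4ccccc4)(c4ccccc4)C(C)(C)C | intermediate
28 | protected core: C1/C5 acetonide, C2 ketone, C4 OTBDPS, complete bicyclic lactone (1S,4R,5S,6R,7S,10S,11R) | CC1(C)O[C@H]2[C@@H]3OC(=O)[C@H](C)[C@@H]3CC[C@H](C)[C@@]2(O1)C(=O)C[C@@H](C)O[Si](c4ccccc4)(c4ccccc4)C(C)(C)C | intermediate
29 | C1/C5 diol with C4 OTBDPS (1S,4R,5S,6R,7S,10S,11R) | O[C@H]1[C@@H]2OC(=O)[C@H](C)[C@@H]2CC[C@H](C)[C@@]1(O)C(=O)C[C@@H](C)O[Si](c3ccccc3)(c3ccccc3)C(C)(C)C | intermediate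
30 | angelic acid [(Z)-2-methylbut-2-enoic acid] | C/C=C(/C)C(=O)O | starting material
31 | angelic 2,4,6-trichlorobenzoic mixed anhydride | C/C=C(/C)C(=O)OC(=O)c1c(Cl)cc(Cl)cc1Cl | intermediate
32 | C5 angelate C4 TBDPS ether (1S,4R,5S,6R,7S,10S,11R) | C/C=C(/C)C(=O)O[C@H]1[C@@H]2OC(=O)[C@H](C)[C@@H]2CC[C@H](C)[C@@]1(O)C(=O)C[C@@H](C)O[Si](c3ccccc3)(c3ccccc3)C(C)(C)C | intermediate
33 | CNP0321985.1 (1S,4R,5S,6R,7S,10S,11R) | C/C=C(/C)C(=O)O[C@H]1[C@@H]2OC(=O)[C@H](C)[C@@H]2CC[C@H](C)[C@@]1(O)C(=O)C[C@@H](C)O | target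

Total step count: 20. Longest linear sequence: 19 steps (steps 1–6 and 8–20; step 7 is the side branch).

Steps most likely to fail

Step 16. The seven-membered closure may lose to premature hydrogen transfer from the stannane or to intramolecular hydrogen translocation (1,5 from C5–H or C2–H, 1,6 from the allylic C6–H), and hydrogen may reach C11 partly on the concave face. The fallback replaces the hydride chain by a donor-free reductive closure and sets out from 26. Vitamin B12 (cyanocobalamin, C63H88CoN14O14P, 10 mol%), Zn and NH4Cl in DMF under visible light should convert the iodide into an alkylcobalt species (trivalent cobalt, formed from monovalent cobalt). This releases the C8 radical reversibly, so the radical is not intercepted by a hydrogen-atom donor before it adds to C7. The C11 radical is then reduced to the enolate and protonated on the convex face. This gives 27 directly and rejoins the route at 27; no new compound is made.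

Step 19. Acylation of the hindered C5 hydroxyl may be slow, and the angeloyl group may isomerize to the E (tigloyl) isomer during activation or heating. The fallback builds the Z double bond on the ester instead of transferring it and sets out from 29. Esterification with the known 2-[bis(2,2,2-trifluoroethoxy)phosphoryl]propanoic acid (DCC, cat. DMAP, CH2Cl2) should give the C5 phosphonopropanoate F4. Still–Gennari olefination of F4 with acetaldehyde (KN(SiMe3)2, 18-crown-6, THF, −78 °C) should then give the angelate and rejoin the route at 32.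

Step 9. The gold-activated alkyne next to the crowded C1 may fail to cyclize in the 5-exo sense (competing 1,3-acyloxy shift or ionization of the propargylic carbonate), so oxygen would not be delivered cleanly to C2. The fallback avoids alkyne hydration and sets out from 10.
- Addition of 1-ethoxyvinyllithium (THF, −78 °C; same Felkin–Anh control as in step 8) should give the enol ether adduct F1.
- Dilute aqueous HCl in THF at 0 °C should convert F1 into the α-hydroxy methyl ketone F2.
- A Paterson boron aldol reaction of F2 with acetaldehyde (the Ipc2BCl enantiomer matched to the 4R adduct, Et3N, Et2O, −78 °C; the first equivalent of reagent engages the tertiary hydroxyl) should give the β-hydroxy ketone F3, whose C4 epimer is a separable diastereomer.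
- Silylation of the secondary hydroxyl (TBDPSCl, imidazole, DMF) rejoins the route at 17.

Further compounds
F0 | step 16 | none | none
F1 | step 9 | enol ether adduct: C1 carbinol bearing a 1-ethoxyvinyl group (C5/C6 acetonide; C7 OBn; C8 OTBS) | CC(C)(C)[Si](C)(C)OCC[C@H](C)[C@@](O)(C(=C)OCC)[C@H]1OC(C)(C)O[C@@H]1COCc1ccccc1
F2 | step 9 | α-hydroxy methyl ketone (C1 OH; C2 acetyl) | CC(C)(C)[Si](C)(C)OCC[C@H](C)[C@@](O)(C(C)=O)[C@H]1OC(C)(C)O[C@@H]1COCc1ccccc1
F3 | step 9 | β-hydroxy ketone with free (4R) hydroxyl | CC(C)(C)[Si](C)(C)OCC[C@H](C)[C@@](O)(C(=O)C[C@@H](C)O)[C@H]1OC(C)(C)O[C@@H]1COCc1ccccc1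
F4 | step 19 | C5 2-[bis(2,2,2-trifluoroethoxy)phosphoryl]propanoate of 29 (mixture at the phosphonate α-carbon) | CC(C(=O)O[C@H]1[C@@H]2OC(=O)[C@H](C)[C@@H]2CC[C@H](C)[C@@]1(O)C(=O)C[C@@H](C)O[Si](c3ccccc3)(c3ccccc3)C(C)(C)C)P(=O)(OCC(F)(F)F)OCC(F)(F)F
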